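The readings come from a simulation for an exercise; the scatter is artificial.

If a catalyst dies on a fixed clock and its rate is first order in starting material, then at equal charges of everything else the logarithm of the charge over what is left at the stall grows in step with the catalyst, so I counted turnovers in the two runs against that rule.

| flask | starting material | partner | catalyst | time |
|---|---|---|---|---|
| Saturday's | 0.200 M | 0.600 M | 0.00100 M |  |
| Sunday's | 0.200 M | 0.600 M | 0.00150 M |  |
| Thursday's | 0.500 M | 0.600 M | 0.00100 M | 15 min |

- Saturday's run (time / min: [product] / M): 0.60: 0.0062; 0.95: 0.0091; 1.5: 0.0138; 2.4: 0.0198; 3.8: 0.0252; 6.0: 0.0321; 9.5: 0.0379; 15: 0.0409
- Sunday's run (time / min: [product] / M): 0.60: 0.0096; 0.95: 0.0133; 1.5: 0.0193; 2.4: 0.0279; 3.8: 0.0365; 6.0: 0.0458; 9.5: 0.0526; 15: 0.0558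

(each reading ± 6 × 10⁻⁴ M)

- Overall: starting material + partner -> product, with catalyst as catalyst.
- Constant volume, constant temperature.
- Readings of a species count what is bound in complexes too.
- "The second partner" is partner.
- An order is taken over about fifteen percent of the charge, up and down.

- reaction order in [catalyst] at the outset, round the charge of the Saturday's run, defined at two percent of the starting material turned into product
- product in the Thursday's run at 15 min, as a share of the starting material charged

At the last reading the Saturday's run stood at 40.9 turnovers and the Sunday's at 37.2, fewer. The rule itself expects fewer: carried from the Saturday's reading it gave the Sunday's run 0.0581 M, or 38.7 turnovers. But the Sunday's reading of 0.0558 M lay below that, by 3.83 times the scatter of one reading, and as both readings carry scatter I took this as a lean, not a proof. So I tried a different picture: the catalyst keeps working while a first-order side path drains the starting material, and the two paths divide the charge.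

For the Saturday's run I reckoned 0.257 as the plateau odds, meaning c(product) over the part of the charge not turned into product at the last reading, which is a selectivity factor between the two paths. The Sunday's run gave 0.387. The odds thus rose by a factor of 1.51 when the catalyst rose by 1.50, which makes my order in catalyst 1.01.

The Thursday's run kept the catalyst and partner of the Saturday's, so I carried the odds over and got a share of 20.4 %, or 0.102 M of product.

The weak link was my assumption that both paths are first order in starting material, and I tried to reforge it from the Saturday's curve. Its first reading over its last gave a clock of 0.253 min⁻¹, and one exponential on that clock predicted 0.0319 M at 6.0 min, where the reading was 0.0321 M. But that shape also fits a catalyst dying on that clock, and the Saturday's and Sunday's runs both held 0.200 M of starting material, so the assumption stayed untested and my number stood as a bet on it.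

The forecast gave 0.93 and 15 %; it read the stall as “the catalyst is dying” and, for the Thursday's run, said “I lean to partial saturation”, which put it below my share of 20.4 %.

The flask gave 1.1 and 20.3 %.

    catalyst + starting material → catalyst-substrate complex (126.6 M⁻¹ min⁻¹)
    catalyst-substrate complex + partner → product + catalyst (3732 M⁻¹ min⁻¹)
    starting material + partner ⇌ idle substrate-reagent adduct, settled at all times (2.620 M⁻¹)
    starting material → decomposed substrate (0.4812 min⁻¹)

The Thursday's share means odds of 0.255, close to the Saturday's 0.257, so the odds survived the larger charge. The main reason for the Thursday's shortfall was the decomposition of starting material: in the run with that step taken away, the Thursday's share at 15 min rose from 20.3 % to 66.1 %.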